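Numbering used throughout: 1 bromanil; 2 dibromo-dimethoxyquinone; 3 its hydroquinone; 4 ketal alcohol; 5 mono-ether phenol; 6 bis-ketal diether; 7 diketone; 8 octabromo diketone (formed in the flask); 9 bis(2,6-dibromophenol); 10 bis(2,3,6-tribromophenol); 11 target.

Remark on the chemistry: ring B is taken at the hydroquinone oxidation level shown by the SMILES, and 11 has no stereocentre.

## Analysis of the target

Compound 11 (C18H6Br8O6) is a linear, centrosymmetric triaryl bis-ether without any stereocentre, so the whole problem is constitutional: eight bromines and four hydroxyls must each end up on the right carbon. Ring B is a hydroquinone with hydroxyls at C1 and C4, bromine at C2 and C5 and aryloxy groups at C3 and C6; rings A and C are identical 2,3,5-tribromo-4-hydroxyphenoxy groups. The sensitive parts are the ring-B hydroquinone, which bromine or air in base oxidises to the quinone, and the outer para-oxygenated phenols, which can lose their ether by attack at the para carbon. The eight C–Br bonds exclude hydrogenolysis, organolithium chemistry and low-valent metal catalysis late in the route. The first difficulty is that each bridging oxygen sits between a bromine and an oxygen substituent on ring B and next to a bromine-bearing carbon on ring A or C, so a direct O-arylation would have to join two crowded, electron-poor partners. The second is the unsymmetrical bromine pattern of the outer rings, with two bromines ortho to the hydroxyl (C3', C5') and one ortho to the ether oxygen (C2'). The strategy rests on the fact that in rings A and C the ether carbon C1' is para to the hydroxyl carbon C4', which has bromine on both neighbours: a 4-oxycyclohexanone gives exactly this pattern on exhaustive alpha-bromination and dehydrobromination, the carbonyl carbon becoming C4'–OH, the alpha carbons C3'–Br and C5'–Br, and the sp3 ether carbon C1'. Ring B consists of three para pairs (O/O, O/O, Br/Br), which is the pattern of a 2,5-disubstituted 3,6-dibromoquinone and therefore of 1.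

## Retrosynthetic reasoning

11 to 10. The two O–CH3 bonds on ring B are cut last. The ring-B hydroquinone is the most easily oxidised part of 11 and would not survive electrophilic bromination, so it stays masked as its dimethyl ether until all eight bromines are in place. The forward step must cleave two alkyl aryl ethers and leave the two diaryl ethers intact; a Lewis-acid-mediated cleavage does this because the halide can only attack the sp3 methyl carbon.

10 to 9. The C2'–Br bond on each outer ring is cut. This carbon is beta to the former ketone and cannot be reached by enol chemistry, so its bromine is added by aromatic substitution once the phenol exists. In 9 the ortho and para carbons of each hydroxyl are all occupied, so the ether oxygen alone directs, and the only free carbons are the two equivalent ones ortho to it. The forward reaction must stop after one bromine per ring.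

9 to 7, through 8. The four C–Br bonds ortho to the outer hydroxyls and the aromaticity of rings A and C are removed together, which turns each outer ring into a 4-aryloxycyclohexanone. The gain is that the crowded diaryl ether becomes an alkyl aryl ether at a secondary sp3 carbon, and the two bromines ortho to each hydroxyl are placed by the ketone and not by a directing group. The forward reaction has to replace all four alpha hydrogens of each ketone (8) and then achieve a twofold dehydrobromination per ring without breaking the C4–O bond.

7 to 6. Each ketone is masked as its ethylene ketal. The alcohol partner then has a single reactive function, and no enolisable ketone is present during the etherifications.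

6 to 5 and 4. One C(sp3)–O bond is cut, giving the phenol 5 as oxygen nucleophile and one molecule of the purchasable ketal alcohol 4. Cutting the aryl C–O bond instead would require substitution on a hexasubstituted benzene. The forward reaction is a redox condensation with displacement at the carbinol carbon; that carbon is not a stereocentre, so inversion is of no consequence.

5 to 3 and 4. The other C(sp3)–O bond is cut in the same way, giving the hydroquinone 3 and a second molecule of 4. The two ether bonds are made in separate operations for a reason. The free hydroquinone 3 can be dehydrogenated by the oxidising half of the redox couple, so it meets that reagent only once and in excess. The mono-ether 5 is no longer a hydroquinone and tolerates the more forcing conditions that its hindered oxygen needs.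

3 to 2 to 1. The hydroquinone comes from its quinone by mild reduction, and the two methoxy groups come from twofold addition–elimination at two carbon–bromine positions of 1. This delivers the whole ring-B pattern, both bromines included, in one operation. The two oxygens that arrive as carbonyl oxygens in 1 become the ether oxygens of rings A and C, and the two that arrive as methoxy become the free hydroxyls of 11.

## Alternatives that were turned down

Alternative 1: Ring B is assembled by a Dötz three-component benzannulation.
- Disconnection: ring B is split into a carbene carbon (the future C–OMe), one carbonyl ligand (the future C–OH) and two C2 units that each already carry an aryloxy group. These are the 1-aryloxyvinyl group of the Cr(CO)5 carbene complex A2 and the alkyne of the aryl ethynyl ether A3.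
- Forward key step: heating A2 with A3 would form three C–C bonds and close ring B as the 4-methoxyphenol A1. The aryloxy-bearing alkyne carbon ends up next to the new hydroxyl, as expected for a terminal alkyne.
- For it: both diaryl ether oxygens are attached before ring B exists, so no oxygen on a crowded ring has to be alkylated or arylated. On this point it is stronger than the chosen route, whose etherifications are among its weaker steps. The two ring-B oxygens also emerge differentiated.
- Against it: the differentiation is of no use because 11 is symmetric. A1 contains none of the eight bromines, so all must be introduced afterwards by electrophilic substitution on three electron-rich rings at once, and ring B of A1 is then the ring most easily oxidised to a quinone. A2 and A3 are not purchasable and each needs several steps, the chromium is stoichiometric, and heteroatom-substituted alkynes are prone to simple insertion without carbonyl incorporation. The sequence would be clearly longer than eight steps.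
- Comparison: the chosen strategy gets the complete ring-B pattern from 1 in one step and lets the aromatisation itself place four of the six outer-ring bromines.

Alternative 2: The outer rings are built by Diels–Alder reaction and aromatised with loss of a carboxyl group.
- Disconnection: each outer ring is cut into the diene A6 and a 2-aryloxyacrylate unit of the bis-acrylate A5, which would be made from 3.
- Forward key step: twofold thermal cycloaddition with "para" regiochemistry and mild acid work-up would give the bis(keto ester) A4. Its ether carbon is quaternary and carries the ester.
- For it: the C–O bonds to the hindered oxygens of 3 are made by addition–elimination at an unhindered acrylate carbon, which avoids a displacement at a secondary cyclohexyl carbon that competes with elimination. The quaternary ether carbon has no hydrogen, so loss of aryloxide before aromatisation is less of a concern. On both points it is as strong as or stronger than the chosen route.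
- Against it: 2-aryloxyacrylates are sluggish dienophiles because the oxygen donor raises the acceptor orbital, and two cycloadditions are needed on one molecule. Two ester carbons are introduced only to be removed again, and the six-membered ring that is constructed can simply be bought as 4. The aromatisation then depends on the carboxyl group, and not the aryloxy group, leaving the quaternary carbon of a 4,4-disubstituted dienone. The end game (third bromination, demethylation) is the same as in the chosen route, so the sequence is no shorter.
- Comparison: the chosen strategy reaches the same kind of cyclohexanone in five steps with no sacrificial carbon and with a hydrogen on C4 that makes the final tautomerisation trivial.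

Alternative 3: Both diaryl ethers are formed by anodic para C–O coupling.
- Disconnection: both diaryl ether C–O bonds are cut on the outer-ring side, giving the dianion of bromanilic acid A8 and two molecules of 2,3,6-tribromophenol A9.
- Forward key step: anodic oxidation of A9 in the presence of the dianion would join each enolic oxygen of ring B to the para carbon of one phenol and give the quinone A7. A7 is one reduction away from 11.
- For it: step economy. All eight bromines and all six oxygens are already in the two partners, and the route would be about three steps. Here it is much stronger than the chosen route.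
- Against it: the oxygen of A8 is the conjugate base of a strong vinylogous acid and is a very poor nucleophile. It has to compete with solvent, with traces of water that would hydroxylate the para carbon instead, and with self-coupling of the oxidised phenol. Each coupling product is a para-oxygenated phenol that is oxidised more easily than A9, so over-oxidation with loss of the new ether is built into the mechanism, and this has to be overcome twice on the same dianion.
- Comparison: the chosen strategy is five steps longer, but every bond is made by a polar step whose site selectivity is fixed by the substrate.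

Key step: step 6

## Route

Step 1
Reactants: 1 bromanil (2,3,5,6-tetrabromo-1,4-benzoquinone)
Product: 2 2,5-dibromo-3,6-dimethoxy-1,4-benzoquinone
Conditions: NaOMe (2.05 equiv), MeOH, 0 °C to rt
Reagents that add atoms: sodium methoxide, C[O-].[Na+]
Why: Addition–elimination on a haloquinone; the first methoxy group turns the carbonyl conjugated to it into a vinylogous ester, so the second methoxide adds at the carbon whose negative charge is taken up by the other carbonyl, which gives the 2,5-pattern. The doubly deactivated product should separate from methanol before a third substitution.

Step 2
Reactants: 2 2,5-dibromo-3,6-dimethoxy-1,4-benzoquinone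
Product: 3 2,5-dibromo-3,6-dimethoxybenzene-1,4-diol
Conditions: Na2S2O4 (aq, excess), EtOAc/H2O, rt, N2
Reagents that add atoms: none
Why: Dithionite reduction of a quinone to its hydroquinone in a two-phase system; C–Br and vinylogous ester groups are untouched, and 3 is used promptly under inert gas.

Step 3
Reactants: 3 2,5-dibromo-3,6-dimethoxybenzene-1,4-diol; 4 1,4-dioxaspiro[4.5]decan-8-ol
Product: 5 2,5-dibromo-4-(1,4-dioxaspiro[4.5]decan-8-yloxy)-3,6-dimethoxyphenol
Conditions: PPh3 (1.2 equiv) and diisopropyl azodicarboxylate (DIAD, 1.2 equiv) premixed at 0 °C, then 4 (1.0 equiv), the mixture added slowly to 3 (2.5 equiv), THF, 0 °C to rt, argon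
Reagents that add atoms: none
Why: Mitsunobu etherification; the ortho bromine makes each hydroxyl of 3 acidic enough to protonate the betaine, and the phenoxide displaces the oxyphosphonium group at the secondary carbon of 4, which is not a stereocentre. Premixing phosphine and azodicarboxylate limits dehydrogenation of the hydroquinone by free azo compound, and the excess of 3 holds the reaction at one ether bond; unreacted 3 is recovered, and any doubly etherified material is 6 and is carried forward.

Step 4
Reactants: 5 2,5-dibromo-4-(1,4-dioxaspiro[4.5]decan-8-yloxy)-3,6-dimethoxyphenol; 4 1,4-dioxaspiro[4.5]decan-8-ol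
Product: 6 8,8'-[(2,5-dibromo-3,6-dimethoxy-1,4-phenylene)bis(oxy)]bis(1,4-dioxaspiro[4.5]decane)
Conditions: 4 (2 equiv), PPh3 (2 equiv), DIAD (2 equiv, added last, dropwise), THF, 0 to 45 °C, argon
Reagents that add atoms: none
Why: Second Mitsunobu etherification; 5 is a bromophenol and no longer a hydroquinone, so the azo compound cannot dehydrogenate it to a quinone, and excess reagents with gentle warming can be used to drive the hindered oxygen between Br and OMe onto the secondary carbon of 4. The ketal keeps the ketone out of the reaction.

Step 5
Reactants: 6 8,8'-[(2,5-dibromo-3,6-dimethoxy-1,4-phenylene)bis(oxy)]bis(1,4-dioxaspiro[4.5]decane)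
Product: 7 4,4'-[(2,5-dibromo-3,6-dimethoxy-1,4-phenylene)bis(oxy)]dicyclohexanone
Conditions: 2 M aq HCl, THF, 40 °C
Reagents that add atoms: water, O
Why: Acid-catalysed hydrolysis of the two dioxolanes; aryl methyl and aryl sec-alkyl ethers are stable to dilute aqueous acid, and the ether carbon is gamma to the new carbonyl, so the saturated ketone cannot lose the aryloxy group by beta-elimination.

Step 6
Reactants: 7 4,4'-[(2,5-dibromo-3,6-dimethoxy-1,4-phenylene)bis(oxy)]dicyclohexanone
Product: 9 4,4'-[(2,5-dibromo-3,6-dimethoxy-1,4-phenylene)bis(oxy)]bis(2,6-dibromophenol), via octabromo diketone 8 (not isolated)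
Conditions: Br2 (8.1 equiv), AcOH, 20 to 45 °C, dark, 7 added to the Br2 solution; then NaOAc (14 equiv), 95 °C
Reagents that add atoms: bromine, BrBr
Why: Acid-catalysed enolisation, autocatalysed by the hydrogen bromide formed, and enol bromination replace all four alpha hydrogens of each ketone, so that 8 with two 2,2,6,6-tetrabromo-4-aryloxycyclohexanone rings accumulates while bromine is still in excess. On buffering and heating, acetate removes H3 and then H5, each anti to an axial alpha bromine, to give on each ring the 2,6-dibromocyclohexa-2,5-dienone that still carries H4, and keto–enol tautomerisation delivers the 2,6-dibromo-4-aryloxyphenol irreversibly. The closest known reaction type is the conversion of cyclohexanones into 2,6-dihalophenols through their 2,2,6,6-tetrahalo ketones, and more generally the bromine-mediated aromatisation of cyclohexanones and cyclohexenones to ortho-bromophenols. No ring is closed and no stereocentre is created; four new C–Br bonds remain in 9 and rings A and C become aromatic. Three selectivities are needed. Reaction on rings A and C and not on ring B is secured because ring B has no hydrogen and no enolisable position. Placement of bromine on the two carbons ortho to the future hydroxyl is secured because only the alpha carbons of a ketone are brominated through the enol. Retention of the C4–O bond is secured by the order of events: every alpha hydrogen is replaced before the first double bond appears, so no enone can deconjugate to a C3=C4 enol ether while free bromine is still present, and the phenol is never exposed to a large excess of free bromine.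

Step 7
Reactants: 9 4,4'-[(2,5-dibromo-3,6-dimethoxy-1,4-phenylene)bis(oxy)]bis(2,6-dibromophenol)
Product: 10 4,4'-[(2,5-dibromo-3,6-dimethoxy-1,4-phenylene)bis(oxy)]bis(2,3,6-tribromophenol)
Conditions: Br2 (2.2 equiv), AcOH (anhydrous), 50 °C, dark
Reagents that add atoms: bromine, BrBr
Why: Electrophilic aromatic bromination; the only unsubstituted carbons of 9 are C3 and C5 of each outer phenol, equivalent and ortho to the diaryl ether oxygen, which directs there because the ortho and para carbons of the hydroxyl are occupied. The first bromine deactivates and crowds the ring, which should hold each ring at the tribromo stage, and anhydrous acidic conditions keep para attack reversible.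

Step 8
Reactants: 10 4,4'-[(2,5-dibromo-3,6-dimethoxy-1,4-phenylene)bis(oxy)]bis(2,3,6-tribromophenol)
Product: 11 2,5-dibromo-3,6-bis(2,3,5-tribromo-4-hydroxyphenoxy)benzene-1,4-diol
Conditions: BBr3 (8 equiv), CH2Cl2, −78 °C to rt; then H2O, aq Na2S2O4 wash
Reagents that add atoms: none
Why: Lewis-acid ether cleavage; BBr3 binds the twisted, di-ortho-substituted methoxy oxygens and bromide attacks the methyl carbon, while the diaryl ethers offer no sp3 carbon and stay intact. The reductive wash keeps ring B at the hydroquinone level.

## Compound list

1 | bromanil (2,3,5,6-tetrabromo-1,4-benzoquinone) | O=C1C(Br)=C(Br)C(=O)C(Br)=C1Br | starting material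
2 | 2,5-dibromo-3,6-dimethoxy-1,4-benzoquinone | COC1=C(Br)C(=O)C(OC)=C(Br)C1=O | intermediate
3 | 2,5-dibromo-3,6-dimethoxybenzene-1,4-diol | COc1c(Br)c(O)c(OC)c(Br)c1O | intermediate
4 | 1,4-dioxaspiro[4.5]decan-8-ol | OC1CCC2(CC1)OCCO2 | starting material
5 | 2,5-dibromo-4-(1,4-dioxaspiro[4.5]decan-8-yloxy)-3,6-dimethoxyphenol | COc1c(Br)c(O)c(OC)c(Br)c1OC2CCC3(CC2)OCCO3 | intermediate
6 | 8,8'-[(2,5-dibromo-3,6-dimethoxy-1,4-phenylene)bis(oxy)]bis(1,4-dioxaspiro[4.5]decane) | COc1c(Br)c(OC2CCC3(CC2)OCCO3)c(OC)c(Br)c1OC2CCC3(CC2)OCCO3 | intermediate
7 | 4,4'-[(2,5-dibromo-3,6-dimethoxy-1,4-phenylene)bis(oxy)]dicyclohexanone | COc1c(Br)c(OC2CCC(=O)CC2)c(OC)c(Br)c1OC3CCC(=O)CC3 | intermediate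
8 | 4,4'-[(2,5-dibromo-3,6-dimethoxy-1,4-phenylene)bis(oxy)]bis(2,2,6,6-tetrabromocyclohexanone) | COc1c(Br)c(OC2CC(Br)(Br)C(=O)C(Br)(Br)C2)c(OC)c(Br)c1OC3CC(Br)(Br)C(=O)C(Br)(Br)C3 | intermediate
9 | 4,4'-[(2,5-dibromo-3,6-dimethoxy-1,4-phenylene)bis(oxy)]bis(2,6-dibromophenol) | COc1c(Br)c(Oc2cc(Br)c(O)c(Br)c2)c(OC)c(Br)c1Oc3cc(Br)c(O)c(Br)c3 | intermediate
10 | 4,4'-[(2,5-dibromo-3,6-dimethoxy-1,4-phenylene)bis(oxy)]bis(2,3,6-tribromophenol) | COc1c(Br)c(Oc2cc(Br)c(O)c(Br)c2Br)c(OC)c(Br)c1Oc3cc(Br)c(O)c(Br)c3Br | intermediate
11 | 2,5-dibromo-3,6-bis(2,3,5-tribromo-4-hydroxyphenoxy)benzene-1,4-diol | Oc1c(Br)cc(Oc2c(O)c(Br)c(Oc3cc(Br)c(O)c(Br)c3Br)c(O)c2Br)c(Br)c1Br | target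

## Step count and least certain steps

Total: 8 steps. Longest linear sequence: 8 steps, from 1 to 11; 4 enters at steps 3 and 4.

Step 6 (key step).
- What may go wrong: the fourfold alpha-bromination of each ring may be incomplete when elimination starts. Double bonds then form while free bromine is still present, an enone can deconjugate through its linear dienol to an enol ether at C4, and bromination of that enol ether breaks the C4–O bond.
- Bromine may also be transferred from the gem-dibromo ketone to freshly formed phenol, so that some rings end up over-brominated and others under-brominated.
- Before buffering, the hydrogen bromide in warm acetic acid may begin to cleave the ring-B methyl ethers.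
- Fallback: this gives up the saturated outer rings and brings them in as aromatic units by addition–elimination on the quinone. From 1, 4-(benzyloxy)phenol with K2CO3 in MeCN should give 2,5-bis[4-(benzyloxy)phenoxy]-3,6-dibromo-1,4-benzoquinone F1. Na2S2O4 reduces it to the hydroquinone 2,5-bis[4-(benzyloxy)phenoxy]-3,6-dibromobenzene-1,4-diol F2, and MeI with K2CO3 in acetone gives the dimethyl ether 1,4-bis[4-(benzyloxy)phenoxy]-2,5-dibromo-3,6-dimethoxybenzene F3. BCl3 with pentamethylbenzene at −78 °C removes the benzyl groups to give the bis-phenol 4,4'-[(2,5-dibromo-3,6-dimethoxy-1,4-phenylene)bis(oxy)]diphenol F4. Br2 (4 equiv) in AcOH then brominates the four carbons ortho to the free hydroxyls, and the route is rejoined at 9.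

Step 3.
- What may go wrong: the azodicarboxylate may dehydrogenate the hydroquinone back to the quinone level. The activated secondary alcohol may dehydrate by elimination. Control over single against double etherification may be poor, although doubly etherified material is not lost because it is 6.
- Fallback: the redox condensation is replaced by a base-mediated displacement on a preformed sulfonate, so that no oxidant is present. From 4, TsCl in pyridine gives 1,4-dioxaspiro[4.5]decan-8-yl 4-methylbenzenesulfonate F5. Compound 3, kept in excess, is then alkylated once with F5 (Cs2CO3, DMF, 60 °C, argon), and the route is rejoined at 5.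

Step 4.
- What may go wrong: the remaining hydroxyl of 5 lies between Br and OMe and is para to an alkoxy group, so protonation of the betaine and displacement at the secondary carbon may both be slow. Elimination of the activated alcohol may then take over and the reaction may stall.
- Fallback: the aryl C–O bonds are formed in place of the alkyl C–O bonds, at the quinone stage, so that the secondary carbon never acts as an electrophile. From 1, the sodium alkoxide of 4 (NaH, THF, 0 °C, slow addition) should give by twofold addition–elimination 2,5-dibromo-3,6-bis(1,4-dioxaspiro[4.5]decan-8-yloxy)-1,4-benzoquinone F6, with the 2,5-pattern set as in step 1. Na2S2O4 reduces it to 2,5-dibromo-3,6-bis(1,4-dioxaspiro[4.5]decan-8-yloxy)benzene-1,4-diol F7. MeI with K2CO3 in acetone methylates both hydroxyls, and the route is rejoined at 6.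

Step 7.
- What may go wrong: a second bromine may enter the same ring. Attack at the para carbon of the free phenol may lead to oxidative loss of the ring-B ether. The reaction may also be incomplete and leave mixtures of bromination levels that are hard to separate.
- Fallback: the phenols are capped so that the ring can no longer form a neutral dienone and a Lewis acid can be used. From 9, MeI with K2CO3 in acetone gives 1,4-dibromo-2,5-bis(3,5-dibromo-4-methoxyphenoxy)-3,6-dimethoxybenzene F8. Br2 (2.2 equiv) with catalytic FeBr3 in CH2Cl2 gives 1,4-dibromo-2,5-dimethoxy-3,6-bis(2,3,5-tribromo-4-methoxyphenoxy)benzene F9. Excess BBr3 cleaves all four methyl ethers, and the route is rejoined at 11.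

## Further compounds

F1 | step 6 | 2,5-bis[4-(benzyloxy)phenoxy]-3,6-dibromo-1,4-benzoquinone | O=C1C(Br)=C(Oc2ccc(OCc3ccccc3)cc2)C(=O)C(Br)=C1Oc4ccc(OCc5ccccc5)cc4
F2 | step 6 | 2,5-bis[4-(benzyloxy)phenoxy]-3,6-dibromobenzene-1,4-diol | Oc1c(Br)c(Oc2ccc(OCc3ccccc3)cc2)c(O)c(Br)c1Oc4ccc(OCc5ccccc5)cc4
F3 | step 6 | 1,4-bis[4-(benzyloxy)phenoxy]-2,5-dibromo-3,6-dimethoxybenzene | COc1c(Br)c(Oc2ccc(OCc3ccccc3)cc2)c(OC)c(Br)c1Oc4ccc(OCc5ccccc5)cc4
F4 | step 6 | 4,4'-[(2,5-dibromo-3,6-dimethoxy-1,4-phenylene)bis(oxy)]diphenol | COc1c(Br)c(Oc2ccc(O)cc2)c(OC)c(Br)c1Oc3ccc(O)cc3
F5 | step 3 | 1,4-dioxaspiro[4.5]decan-8-yl 4-methylbenzenesulfonate | Cc1ccc(cc1)S(=O)(=O)OC1CCC2(CC1)OCCO2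
F6 | step 4 | 2,5-dibromo-3,6-bis(1,4-dioxaspiro[4.5]decan-8-yloxy)-1,4-benzoquinone | O=C1C(Br)=C(OC2CCC3(CC2)OCCO3)C(=O)C(Br)=C1OC4CCC5(CC4)OCCO5
F7 | step 4 | 2,5-dibromo-3,6-bis(1,4-dioxaspiro[4.5]decan-8-yloxy)benzene-1,4-diol | Oc1c(Br)c(OC2CCC3(CC2)OCCO3)c(O)c(Br)c1OC4CCC5(CC4)OCCO5
F8 | step 7 | 1,4-dibromo-2,5-bis(3,5-dibromo-4-methoxyphenoxy)-3,6-dimethoxybenzene | COc1c(Br)c(Oc2cc(Br)c(OC)c(Br)c2)c(OC)c(Br)c1Oc3cc(Br)c(OC)c(Br)c3
F9 | step 7 | 1,4-dibromo-2,5-dimethoxy-3,6-bis(2,3,5-tribromo-4-methoxyphenoxy)benzene | COc1c(Br)c(Oc2cc(Br)c(OC)c(Br)c2Br)c(OC)c(Br)c1Oc3cc(Br)c(OC)c(Br)c3Br
A1 | alternative 1 | 4-methoxy-2,5-bis(4-methoxyphenoxy)phenol | COc1cc(Oc2ccc(OC)cc2)c(O)cc1Oc3ccc(OC)cc3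
A2 | alternative 1 | pentacarbonyl{methoxy[1-(4-methoxyphenoxy)ethenyl]carbene}chromium | COC(=[Cr])C(=C)Oc1ccc(OC)cc1.[C-]#[O+].[C-]#[O+].[C-]#[O+].[C-]#[O+].[C-]#[O+]
A3 | alternative 1 | 1-(ethynyloxy)-4-methoxybenzene | C#COc1ccc(OC)cc1
A4 | alternative 2 | dimethyl 1,1'-[(2,5-dibromo-3,6-dimethoxy-1,4-phenylene)bis(oxy)]bis(4-oxocyclohexane-1-carboxylate) | COc1c(Br)c(OC2(CCC(=O)CC2)C(=O)OC)c(OC)c(Br)c1OC3(CCC(=O)CC3)C(=O)OC
A5 | alternative 2 | dimethyl 2,2'-[(2,5-dibromo-3,6-dimethoxy-1,4-phenylene)bis(oxy)]bis(prop-2-enoate) | COc1c(Br)c(OC(=C)C(=O)OC)c(OC)c(Br)c1OC(=C)C(=O)OC
A6 | alternative 2 | 2-(trimethylsilyloxy)buta-1,3-diene | C=CC(=C)O[Si](C)(C)C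
A7 | alternative 3 | 2,5-dibromo-3,6-bis(2,3,5-tribromo-4-hydroxyphenoxy)-1,4-benzoquinone | O=C1C(Br)=C(Oc2cc(Br)c(O)c(Br)c2Br)C(=O)C(Br)=C1Oc3cc(Br)c(O)c(Br)c3Br
A8 | alternative 3 | bromanilic acid (2,5-dibromo-3,6-dihydroxy-1,4-benzoquinone), used as its dianion | O=C1C(Br)=C(O)C(=O)C(Br)=C1O
A9 | alternative 3 | 2,3,6-tribromophenol | Oc1c(Br)c(Br)ccc1Br
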